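At early times the ochre run gives 5.7% of X after 1.00 h and 26.5% after 6.00 h, each reading with a scatter of 1 percentage point.

| setting | ochre | Thursday's | Tuesday's | Friday's | Monday's | Wednesday's | Saturday's |
|---|---|---|---|---|---|---|---|
| Z | 22 mM | 80 mM | 5.0 mM | 40 mM | 12 mM | 40 mM | 20 mM |
| J | 1.1 equiv | 1.10 equiv | 0.740 equiv | 1.10 equiv | 0.740 equiv | 4.40 equiv | 1.10 equiv |
| Q | 2 mol% | 1.2 mol% | 2 mol% | 3 mol% | 2 mol% | 2 mol% | 2 mol% |
| remark | run made earlier |  |  |  |  |  |  |
| time |  | 30 h | 30 h | 30 h | 30 h | 30 h | 30 h |

- ochre (time / h: X / %): 0.500: 2.4; 1.00: 5.7; 2.50: 12.2; 6.00: 26.5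

(standard deviation of a reading: 1 percentage point)

- no earlier run changes the charge of Q; that part of a forecast is a guess

* the flasks put in order of amount of X, in percent of the Z charged, best first, at 30 h (Thursday's / Tuesday's / Friday's / Monday's / Wednesday's / Saturday's)
* the amount of X, in percent of the Z charged of the flask you put first, at 30 h
* the amount of X, in percent of the Z charged of the flask you put last, at 30 h

These readings come from one charge, so two simple views fit them. The forecast's view is a direct meeting of Z and J, “rate ∝ [Z][J]”. On that view more J speeds a flask, and dilution slows it through both partners.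

My view is a chain. Q is an initiator. It feeds a carrier present in traces, carriers die in pairs, the carrier consumes Z, and J closes the cycle. Then, while J lasts, Z decays first order, J stays out of the rate, and the constant follows the square root of the Q concentration. That root is a guess, since no earlier run changes Q.

From the last ochre reading I take k_O, the ochre constant, which is minus the natural log of the fraction of Z left, taken as one minus the fraction of X, divided by the time: 0.0513 /h. It is a reading and carries the scatter. The ochre flask starts with 0.440 mM of Q. Another flask gets k, which is k_O times the root of its Q concentration over the ochre's, and its fraction of Z left is exp(−kt). Loading is reckoned on Z, so Tuesday's starts with 0.100 mM of Q and Friday's with 1.20 mM.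

My first round gives Friday's 92.1%, Thursday's 89.7%, Wednesday's 87.5%, Saturday's 77.0%, Monday's 67.9% and Tuesday's 52.0%. The second round puts that back. Monday's answer asks 8.15 mM of J against 8.88 mM charged, so J lasts in Monday's and the answer stands. I put Friday's first and Tuesday's last.

The forecast reads Wednesday's > Thursday's > Friday's > Saturday's > Monday's > Tuesday's, with 96% for the first flask and 21% for the last. We part on Wednesday's, which it puts first and I third, and on Tuesday's, where I stand 31 points higher.

The simulation gives Friday's > Thursday's > Wednesday's > Saturday's > Monday's > Tuesday's, with 91.9% and 51.6%. Wednesday's, with 4.40 equiv of J and 2 mol% of Q, reaches 87.2%, less than Friday's with 1.10 equiv of J and 3 mol% of Q.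

    2 E → D (k = 8.00 × 10⁸ /M/s)
    Q → 2 E (k = 7.10 × 10⁻⁷ /s)
    J + G → X + E (k = 13000 /M/s)
    Z + E → G (k = 23000 /M/s)

The forecast's view has its ground in a neighbour of Friday's with 0.280 equiv of J, where the J charge counts. The Q is Friday's, so my first round again says 92.1%. The second round asks 36.9 mM of J against 11.2 mM charged. J is then the limiting reagent, and X stops at the J charge. At 30.0 h that neighbour holds X at 28.0%, J at 0% and Z at 71.6%.

The runs are calculated with constants of no real substance.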